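The next run takes the catalyst down from 5.8 mM to 3.9 mM. The decision is whether to leave that charge and stir for 8.0 h, or to raise it again.

- south-west: starting material 0.099 M; coupling partner 0.0891 M; catalyst 5.8 mM; run made earlier
- flask: starting material 0.099 M; coupling partner 0.0891 M; catalyst 3.9 mM; time 8.0 h

- south-west (time / h: target / %, over-reaction product / %): 0.333: 7.5, 0; 0.667: 12.5, 4.2; 1.00: 18.0, 1.4; 1.33: 22.6, 5.9; 1.50: 24.0, 3.7; 2.00: 28.5, 5.7; 2.50: 30.5, 7.5

(standard deviation of a reading: 1 percentage point)

* the state of affairs at 8.0 h: stopped, and by what, or still going (it is still moving / no working catalyst is left / the coupling partner has run out first / all of the starting material has reacted)
* how much target there is at 8.0 h, in percent of the starting material charged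
* how much over-reaction product there is at 8.0 h, in percent of the starting material charged

- percentages count the starting material that a species holds: one side product counts as two
- target is meant together with its crystals
- solid, in amounts per volume of the solution: crystals
- the numbers in the tables scatter by 1 percentage point (one standard deviation)
- steps thought possible: coupling partner + target -> over-reaction product; starting material + coupling partner + catalyst -> catalyst + target; starting material + target -> side product; crystals <-> target
- the reaction counts as stopped when no species that holds the starting material changes by six tenths of a point or more over the second half of the time
- no earlier run changes the charge of catalyst; that part of a forecast is a guess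

Target forms from starting material, coupling partner and catalyst, and the catalyst comes back. The rate is therefore taken as κ·c_catalyst·c_start·c_partner, and its catalyst dependence is a guess, since no earlier run changes that charge. Time then counts as the product of catalyst and hours. In that product the flask offers twice what the south-west run had at its last reading, more than that run's span.

Coupling partner is charged at less than starting material, so it is the limiting reagent. In the main step both lose the same turnover x. With the coupling partner taken by over-reaction left aside in this reckoning, the rate integrates in closed form:

ln[(c_partner,charged·c_start)/(c_start,charged·c_partner)] = κ·c_catalyst·t·(c_start,charged − c_partner,charged).

At 2.50 h the south-west run reads 38.0% as target plus over-reaction product, so x = 0.0376 M. This reading gives κ = 8.19 L² mol⁻² min⁻¹, the catalyst-normalised constant, and it carries the scatter.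

For the flask, the logarithm's argument becomes 1.16, which puts main-step turnover at 55.9% of the starting material charged. That is more than the south-west reading, so the charge stays and the flask is read at 8.0 h.

The forecast says it is still moving, with 33% target and 18% over-reaction product, “though this scaling is a guess”.

The flask gives: it is still moving, 28.8% target, 17.5% over-reaction product.

    coupling partner + target → over-reaction product (k = 0.0710 L mol⁻¹ min⁻¹)
    starting material + coupling partner + catalyst → catalyst + target (k = 9.70 L² mol⁻² min⁻¹)
    starting material + target → side product (k = 0.0180 L mol⁻¹ min⁻¹)
    crystals ⇌ target, rate k4*(cs4 - [target]) while solid is left; crystals form when [target] > cs4 (solubility = 13.0 mM, k = 0.270 min⁻¹)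

The flask keeps 41.1% of its starting material at 8.00 h, in part because coupling partner is consumed, acting together with the reading being taken at that time. Conversion in the flask stands at 58.9%, against 82.2% in the same run without that consumption. Main-step turnover in the flask is target, over-reaction product and half of the side product, 52.6% against the reckoned 55.9%. For a neighbour flask charged like this one but with 0.036 M of coupling partner, κ gives 26.1%. That neighbour flask holds 25.2% by the same count.

All runs are calculated for an exercise.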